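**Plan**
- Retrosynthesis: the C4 ketone is lowered to a C4 methyl ether and both phenols are masked as triisopropylsilyl (TIPS) ethers; ring C is then cut at O1–C2 and C3–C4 in one operation.
- Enabling feature: O1–C2 and C3–C4 are the only bonds of ring C that tie a salicyl unit (ring A, O1, C4) to a vinylarene unit (C3, C2, ring B), so ring C is the [4+2] adduct of an ortho-quinone methide and a styrene.
- Forward: rings A and B enter as 2,4-dihydroxybenzaldehyde and 4-hydroxybenzaldehyde; each is C-prenylated and silylated, and the ring B aldehyde is methylenated.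
- Ring C is closed last among the rings by the three-component union of aldehyde, trimethyl orthoformate and styrene, followed by C4 oxidation and desilylation.
- Stereochemistry: C2 (S) is set in the cycloaddition by a chiral confined imidodiphosphorimidate counter-anion; the C4 centre formed with it is erased on oxidation, and the final steps are non-basic so that C2 is not scrambled by ring opening.

Key step: step 6

Remark: flavonoid numbering is used (O1, C2, C3, C4 in ring C; C5–C8 in ring A; primed positions in ring B); "prenyl" means 3-methylbut-2-en-1-yl.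
Assumption: the sense of induction of the imidodiphosphorimidate acid cannot be predicted with confidence; the antipode that leads to the 2S series is fixed in a trial run, and the route is written for it.

**Step 1**
Reactants: 1 2,4-dihydroxybenzaldehyde; 2 prenyl bromide
Product: 3 2,4-dihydroxy-3-prenylbenzaldehyde
Conditions: KOH, H2O, 0 °C to rt; acidic work-up, chromatography
Reagents that add atoms: none
Why: Direct C-alkylation of an ambident phenoxide in water, where solvation of the oxygens disfavours O-alkylation and the resorcinol carbon C3 between the two oxygens is the most nucleophilic ring position; a modest-yielding but known prenylation whose C5 and O-alkylated by-products are separated.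

**Step 2**
Reactants: 3 2,4-dihydroxy-3-prenylbenzaldehyde
Product: 4 2-hydroxy-3-prenyl-4-(triisopropylsilyloxy)benzaldehyde
Conditions: TIPSCl (1.05 equiv), imidazole, DMF, 0 °C to rt
Reagents that add atoms: triisopropylsilyl chloride, CC(C)[Si](Cl)(C(C)C)C(C)C
Why: Imidazole-promoted silylation; the C2 hydroxyl is hydrogen-bonded to the aldehyde and flanked on both sides, so one equivalent of silyl chloride should react only at the free, more acidic C4 hydroxyl.

**Step 3**
Reactants: 5 4-hydroxybenzaldehyde; 2 prenyl bromide
Product: 6 4-hydroxy-3-prenylbenzaldehyde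
Conditions: KOH, H2O, rt; acidic work-up, chromatography
Reagents that add atoms: none
Why: The same aqueous phenoxide C-alkylation; with the para position blocked by the formyl group the prenyl unit can only enter ortho to the hydroxyl, and the mono-C-prenyl product is separated from the O-prenyl ether and recovered 5.

**Step 4**
Reactants: 6 4-hydroxy-3-prenylbenzaldehyde
Product: 7 3-prenyl-4-(triisopropylsilyloxy)benzaldehyde
Conditions: TIPSCl, imidazole, DMF, rt
Reagents that add atoms: triisopropylsilyl chloride, CC(C)[Si](Cl)(C(C)C)C(C)C
Why: Standard silylation of a phenol; the TIPS ether is chosen because it should tolerate the ylide of step 5 and the strong acid of step 6.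

**Step 5**
Reactants: 7 3-prenyl-4-(triisopropylsilyloxy)benzaldehyde
Product: 8 3-prenyl-4-(triisopropylsilyloxy)styrene
Conditions: MePPh3Br, KOtBu, THF, 0 °C to rt
Reagents that add atoms: methyltriphenylphosphonium bromide, C[P+](c1ccccc1)(c1ccccc1)c1ccccc1.[Br-]
Why: Wittig methylenation of an aromatic aldehyde with a non-stabilised ylide; the aryl silyl ether and the trisubstituted prenyl alkene are inert to the ylide at 0 °C.

**Step 6**
Reactants: 4 2-hydroxy-3-prenyl-4-(triisopropylsilyloxy)benzaldehyde; 8 3-prenyl-4-(triisopropylsilyloxy)styrene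
Product: 11 (2S,4S)-4-methoxy-8-prenyl-2-[3-prenyl-4-(triisopropylsilyloxy)phenyl]-7-(triisopropylsilyloxy)chroman, via dimethyl acetal 9 (not isolated), via ortho-quinone methide cation 10 (not isolated)
Conditions: HC(OMe)3 (2 equiv), imidodiphosphorimidate Brønsted acid (BINOL-derived, N-triflyl, 5 mol%; the antipode that gives 2S,4S), toluene, −40 °C, slow addition of 8 (1.5 equiv); chromatography to isolate the cis isomer
Reagents that add atoms: trimethyl orthoformate, COC(OC)OC
Why: Proposed new method: the confined strong acid converts 4 with the orthoformate into acetal 9 and ionises it to the O-methyl oxocarbenium ion 10, an O-protonated ortho-quinone methide held by its phenol hydrogen bond to the chiral anion; the CH2 terminus of styrene 8 adds to C4 and the phenol oxygen collapses on the resulting para-silyloxybenzyl cation at C2, an asynchronous inverse-demand oxa-[4+2] cycloaddition. The closest known chemistry is the racemic acid-catalysed three-component coupling of salicylaldehydes, orthoformates and styrenes to 2-aryl-4-alkoxychromans, together with chiral phosphoric acid-catalysed [4+2] reactions of ortho-quinone methides. Ring C closes as a six-membered ring by intermolecular C3–C4 bond formation followed by O1–C2 closure onto the benzylic cation, a formal [4+2] annulation. C4 is set by the face of the ion-paired oxocarbenium that the catalyst pocket leaves open, and C2 by the endo-type placement of the aryl group in the same pocket, which should give the 2,4-cis (2S,4S) isomer; only this isomer is carried on, because a trans isomer formed on the same cation face would be 2R. Chemo- and regioselectivity rest on the para-silyloxy group of 8, which makes the vinyl CH2 far more nucleophilic than the prenyl alkenes and places the cation at C2; the low temperature and the buffering excess of orthoformate should keep the acid from protonating the prenyl groups, from closing the ortho-prenylphenol of 4 to a dimethylchroman and from oligomerising 8.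

**Step 7**
Reactants: 11 (2S,4S)-4-methoxy-8-prenyl-2-[3-prenyl-4-(triisopropylsilyloxy)phenyl]-7-(triisopropylsilyloxy)chroman
Product: 13 (2S)-8-prenyl-2-[3-prenyl-4-(triisopropylsilyloxy)phenyl]-7-(triisopropylsilyloxy)chroman-4-one, via methyl hemiketal 12 (not isolated)
Conditions: DDQ (1.2 equiv), CH2Cl2/pH 7 phosphate buffer (10:1), 0 °C
Reagents that add atoms: water, O
Why: DDQ oxidation of an electron-rich benzylic ether: hydride abstraction from C4–H, activated by the methoxy group and by the para-silyloxy and ortho-alkoxy substituents of ring A, is followed by capture by water to hemiketal 12 and loss of methanol; C2 is untouched, and the ketone formed deactivates ring A against further oxidation at 0 °C.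

**Step 8**
Reactants: 13 (2S)-8-prenyl-2-[3-prenyl-4-(triisopropylsilyloxy)phenyl]-7-(triisopropylsilyloxy)chroman-4-one
Product: 14 glabrol, (2S)-7-hydroxy-2-(4-hydroxy-3-prenylphenyl)-8-prenylchroman-4-one
Conditions: HF·pyridine, pyridine, THF, 0 °C to rt
Reagents that add atoms: none
Why: Fluoride cleavage of both aryl silyl ethers under buffered acidic conditions, which avoid the phenoxide- or enolate-triggered retro-oxa-Michael opening of ring C that would racemise C2, and which should be too mild to cyclise the freed ortho-prenylphenols.

**Compound list**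
1 | 2,4-dihydroxybenzaldehyde | O=Cc1ccc(O)cc1O | starting material
2 | prenyl bromide (1-bromo-3-methylbut-2-ene) | CC(C)=CCBr | starting material
3 | 2,4-dihydroxy-3-prenylbenzaldehyde | O=Cc1ccc(O)c(CC=C(C)C)c1O | intermediate
4 | 2-hydroxy-3-prenyl-4-(triisopropylsilyloxy)benzaldehyde | O=Cc1ccc(O[Si](C(C)C)(C(C)C)C(C)C)c(CC=C(C)C)c1O | intermediate
5 | 4-hydroxybenzaldehyde | O=Cc1ccc(O)cc1 | starting material
6 | 4-hydroxy-3-prenylbenzaldehyde | O=Cc1ccc(O)c(CC=C(C)C)c1 | intermediate
7 | 3-prenyl-4-(triisopropylsilyloxy)benzaldehyde | O=Cc1ccc(O[Si](C(C)C)(C(C)C)C(C)C)c(CC=C(C)C)c1 | intermediate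
8 | 3-prenyl-4-(triisopropylsilyloxy)styrene | C=Cc1ccc(O[Si](C(C)C)(C(C)C)C(C)C)c(CC=C(C)C)c1 | intermediate
9 | 2-(dimethoxymethyl)-6-prenyl-5-(triisopropylsilyloxy)phenol (dimethyl acetal of 4) | COC(OC)c1ccc(O[Si](C(C)C)(C(C)C)C(C)C)c(CC=C(C)C)c1O | intermediate (not isolated)
10 | O-methyl oxocarbenium ion of 4 (O-protonated ortho-quinone methide with methoxy on the future C4), ion-paired with the catalyst anion | C[O+]=Cc1ccc(O[Si](C(C)C)(C(C)C)C(C)C)c(CC=C(C)C)c1O | intermediate (not isolated)
11 | (2S,4S)-4-methoxy-8-prenyl-2-[3-prenyl-4-(triisopropylsilyloxy)phenyl]-7-(triisopropylsilyloxy)chroman (2,4-cis) | CC(C)=CCc1cc([C@@H]2C[C@H](OC)c3ccc(O[Si](C(C)C)(C(C)C)C(C)C)c(CC=C(C)C)c3O2)ccc1O[Si](C(C)C)(C(C)C)C(C)C | intermediate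
12 | (2S)-4-hydroxy-4-methoxy-8-prenyl-2-[3-prenyl-4-(triisopropylsilyloxy)phenyl]-7-(triisopropylsilyloxy)chroman (C4 methyl hemiketal, either C4 configuration) | CC(C)=CCc1cc([C@@H]2CC(O)(OC)c3ccc(O[Si](C(C)C)(C(C)C)C(C)C)c(CC=C(C)C)c3O2)ccc1O[Si](C(C)C)(C(C)C)C(C)C | intermediate (not isolated)
13 | (2S)-8-prenyl-2-[3-prenyl-4-(triisopropylsilyloxy)phenyl]-7-(triisopropylsilyloxy)chroman-4-one | CC(C)=CCc1cc([C@@H]2CC(=O)c3ccc(O[Si](C(C)C)(C(C)C)C(C)C)c(CC=C(C)C)c3O2)ccc1O[Si](C(C)C)(C(C)C)C(C)C | intermediate
14 | glabrol, (2S)-7-hydroxy-2-(4-hydroxy-3-prenylphenyl)-8-prenylchroman-4-one | CC(C)=CCc1cc([C@@H]2CC(=O)c3ccc(O)c(CC=C(C)C)c3O2)ccc1O | target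

**Step count and risks**
Total steps: 8. Longest linear sequence: 6 steps (steps 3, 4, 5, 6, 7 and 8, from 4-hydroxybenzaldehyde).

Step 6 (proposed new method). What may go wrong: insufficient facial discrimination of the strongly stabilised oxocarbenium ion by the chiral anion, or endo/exo leakage that delivers the 2R centre. Acid-driven side processes are also possible: cationic oligomerisation of the styrene, cyclisation of the ortho-prenylphenol, and re-ionisation of the product at C4 or C2. The fallback uses known chemistry, sets out from 4 and 8 and returns at 13. The same three components are joined with an achiral acid (TsOH, 10 mol%, HC(OMe)3, CH2Cl2, 0 °C), the established racemic three-component chroman synthesis, to give racemic 4-methoxy-8-prenyl-2-[3-prenyl-4-(triisopropylsilyloxy)phenyl]-7-(triisopropylsilyloxy)chroman F1 as a mixture of C4 epimers. DDQ in wet CH2Cl2, as in step 7, should convert both epimers into racemic 8-prenyl-2-[3-prenyl-4-(triisopropylsilyloxy)phenyl]-7-(triisopropylsilyloxy)chroman-4-one F2. A kinetic resolution by asymmetric transfer hydrogenation (RuCl[(R,R)-TsDPEN](p-cymene), HCO2H/Et3N, rt, stopped near half conversion; the catalyst antipode is the one expected to consume the 2R ketone) should then reduce the 2R enantiomer to (2R,4R)-8-prenyl-2-[3-prenyl-4-(triisopropylsilyloxy)phenyl]-7-(triisopropylsilyloxy)chroman-4-ol F3 and leave the 2S ketone, which is 13 and is separated by chromatography. The stereocentre then comes from a resolution and not from the cycloaddition.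

Step 7. What may go wrong: competing hydride abstraction at the doubly activated benzylic–allylic CH2 groups of the prenyl side chains or at C2–H, giving dehydrogenated or ring-opened material. The fallback sets out from 11 and returns at 13. Acid-catalysed SN1 exchange of the benzylic methoxy group for hydroxyl (TsOH cat., THF/H2O, rt) should give (2S)-8-prenyl-2-[3-prenyl-4-(triisopropylsilyloxy)phenyl]-7-(triisopropylsilyloxy)chroman-4-ol F4 as a mixture of C4 epimers. Dess–Martin periodinane (NaHCO3, CH2Cl2, 0 °C) then oxidises the secondary benzylic alcohol to 13 without any hydride-abstracting oxidant.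

Step 1. What may go wrong: O-alkylation, attack at C5 and double alkylation of the ambident dianion, which lower the throughput of the C3 isomer. The fallback sets out from 1 and returns at 3. Chelation-controlled O-alkylation of the free C4 hydroxyl with 3-chloro-3-methylbut-1-yne (K2CO3, KI, CuI cat., acetone, 50 °C) should give 2-hydroxy-4-(2-methylbut-3-yn-2-yloxy)benzaldehyde F5. Semihydrogenation (H2, Lindlar catalyst, that is Pd on CaCO3 poisoned with Pb(OAc)2, quinoline, EtOAc) should give 2-hydroxy-4-(2-methylbut-3-en-2-yloxy)benzaldehyde F6. An aromatic Claisen rearrangement (N,N-diethylaniline, 130 °C) then transfers the allyl unit with allylic inversion to C3, the position favoured by the bond fixation of the chelated salicylaldehyde, and delivers the linear prenyl group of 3.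

**Further compounds**
F1 | step 6 | racemic 4-methoxy-8-prenyl-2-[3-prenyl-4-(triisopropylsilyloxy)phenyl]-7-(triisopropylsilyloxy)chroman (mixture of C4 epimers) | CC(C)=CCc1cc(C2CC(OC)c3ccc(O[Si](C(C)C)(C(C)C)C(C)C)c(CC=C(C)C)c3O2)ccc1O[Si](C(C)C)(C(C)C)C(C)C
F2 | step 6 | racemic 8-prenyl-2-[3-prenyl-4-(triisopropylsilyloxy)phenyl]-7-(triisopropylsilyloxy)chroman-4-one | CC(C)=CCc1cc(C2CC(=O)c3ccc(O[Si](C(C)C)(C(C)C)C(C)C)c(CC=C(C)C)c3O2)ccc1O[Si](C(C)C)(C(C)C)C(C)C
F3 | step 6 | (2R,4R)-8-prenyl-2-[3-prenyl-4-(triisopropylsilyloxy)phenyl]-7-(triisopropylsilyloxy)chroman-4-ol | CC(C)=CCc1cc([C@H]2C[C@@H](O)c3ccc(O[Si](C(C)C)(C(C)C)C(C)C)c(CC=C(C)C)c3O2)ccc1O[Si](C(C)C)(C(C)C)C(C)C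
F4 | step 7 | (2S)-8-prenyl-2-[3-prenyl-4-(triisopropylsilyloxy)phenyl]-7-(triisopropylsilyloxy)chroman-4-ol (mixture of C4 epimers) | CC(C)=CCc1cc([C@@H]2CC(O)c3ccc(O[Si](C(C)C)(C(C)C)C(C)C)c(CC=C(C)C)c3O2)ccc1O[Si](C(C)C)(C(C)C)C(C)C
F5 | step 1 | 2-hydroxy-4-(2-methylbut-3-yn-2-yloxy)benzaldehyde | O=Cc1ccc(OC(C)(C)C#C)cc1O
F6 | step 1 | 2-hydroxy-4-(2-methylbut-3-en-2-yloxy)benzaldehyde | O=Cc1ccc(OC(C)(C)C=C)cc1O
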